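**Numbering used throughout**

Atoms: C1 = geranyl bridgehead next to C8Me2; C2 = ketone; C3 = aroyl-bearing carbon; C4 = enol carbon; C5 = geranyl bridgehead next to C6H2; C7 = prenyl methine; C9 = bridging ketone. Ring A = C1–C2–C3–C4–C5–C9; ring B = C1–C8–C7–C6–C5–C9.

Compounds: 1 prenol; 2 epoxy alcohol; 3 epoxy tosylate; 4 epoxy iodide; 5 1,5-dimethoxycyclohexa-1,4-diene; 6 geranyl bromide; 7 6-geranyl diene; 8 cyclisation precursor; 9 bridged methyl ketal; 10 hydroxy ketone; 11 xanthate; 12 C7-allyl compound; 13 C7-prenyl compound; 14 vinylogous ester; 15 1,5-digeranyl vinylogous ester; 16 3,4-dihydroxybenzoic acid; 17 tris-silyl derivative; 18 aroyl chloride; 19 C3-aroyl compound; 20 bis-silyl enol; 21 target.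

## Analysis of the target

- The target is a bicyclo[3.3.1]nonane-2,4,9-trione of the type B acylphloroglucinol family. Ring A is an enolised β-triketone carrying the 3,4-dihydroxybenzoyl group on C3, and ring B is a carbocycle with a gem-dimethyl carbon (C8) and a prenyl-bearing methine (C7).
- There are three stereocentres, (1S,5S,7R). C1 and C5 are quaternary bridgeheads, each with a geranyl group, and the one-carbon bridge ties them together, so they form a single stereochemical element (the sense of the bicycle).
- C7 is the second element. Its prenyl group is exo, that is, equatorial on the chair of ring B and turned away from ring A.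
- Sensitive groups are the five trisubstituted alkenes (acid, electrophiles, oxidants, metathesis catalysts), the catechol (air and base) and the enolised triketone. The two non-enolisable 1,3-dicarbonyl units C2–C1–C9 and C4–C5–C9 can be cleaved by hydroxide.
- The difficulty is congestion. C1, C8 and C5/C9 form a run of fully substituted carbons, the C9 ketone sits between two quaternary centres, and the C1–C8 bond joins a bridgehead to a gem-dimethyl carbon.
- The plan rests on two features. C5 lies between two oxygenated carbons, C4 and C9, which can be written as the two diastereotopic methyl enol ethers of a symmetric cyclohexadiene. C8, next to C7, can be offered as the tertiary end of an epoxide, so the C1–C8 bond can be made while ring B closes.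

## Retrosynthetic reasoning

**21 to 19 (O–Si and O–CH3).** The catechol and the C4 enol are unmasked last, because the free triketone–catechol is the least robust form. Target 21 comes from bis-silyl enol 20 by fluoride, and 20 from the C4 methyl enol ether 19 by demethylation. The forward steps must avoid acid (alkenes) and hydroxide (retro-Claisen).

**19 to 15 and 18 (C3–aroyl bond).** C3 is the α-carbon of a vinylogous ester and can be metalated once C1 is quaternary, so the aroyl group is introduced on 15 with acid chloride 18. Doing this late keeps the electrophilic 2-acyl vinylogous ester away from the strong bases of the earlier steps. Chloride 18 goes back through silyl ester 17 to acid 16.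

**15 to 14 and 6 (C1–geranyl bond).** The C1 bridgehead hydrogen of 14 is flanked by the C2 and C9 carbonyls, so the second geranyl group can be added by bridgehead deprotonation and alkylation with 6. The bicycle allows only one configuration at C1, so nothing new has to be controlled.

**14 to 13 (C2 carbonyl).** The C2 oxygen is removed to the C2 methylene of enol ether 13. Forward, this is an allylic oxidation of the position activated by the enol ether. It turns the acid-labile enol ether into a robust vinylogous ester and makes C1–H acidic.

**13 to 10 (C7–prenyl bond).** The prenyl group is traced through allyl compound 12 and xanthate 11 to the C7 alcohol of 10. A C7 radical is attacked from the open exo face, which is the target configuration, so the configuration of the C7 oxygen itself is not needed beyond this point.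

**10 to 8 (C1–C8 bond, ring B).** This is the key disconnection. Cutting C1–C8 and restoring a C7–C8 epoxide and a C9 enol ether gives the symmetric diene 8, whose only stereocentre is the epoxide carbon. Forward, ring B closes, both bridgeheads are set from that one centre, and the C7 oxygen and the gem-dimethyl group arrive with the electrophile. Bridged ketal 9 is the form in which the product is expected to leave the ring closure.

**8 to 7 and 4; 7 to 5 and 6; 4 to 1.** The quaternary carbon of 8 is assembled by two alkylations of diene 5 at the carbon between its enol ethers, first with 6 and then with iodide 4. The epoxide goes in last, so that no carbanion is generated next to it. Iodide 4 comes from tosylate 3, made by catalytic asymmetric epoxidation of prenol 1 through epoxy alcohol 2.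

## Alternatives that were turned down

**Alternative 1:** The disconnection is C5–C6 and C6–C9, as a cyclopropane. A diazo ketone chain on the quaternary carbon of the same kind of symmetric diene (A1) is decomposed by CuOTf, a monovalent copper salt, with a chiral bis(oxazoline). The carbene adds to one enantiotopic enol ether and gives the methoxycyclopropyl ketone A2, a cyclopentanone fused to a donor–acceptor cyclopropane, whose later C6–C9 cleavage would reveal ring B.
- For: desymmetrisation is under catalyst control, two bonds form at once, and the electrophilic carbene is well matched with an enol ether. A1 is as short to make as 8. On reagent control this plan is at least as strong as the chosen one, since selection does not depend on a chair-versus-boat preference of a flexible chain.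
- Against: A2 has neither the C8 methyl groups nor the C7 substituent. After cyclopropane opening, C8 must be methylated twice between a quaternary bridgehead and the C7 ketone. The C7 ketone must then be turned into an exo prenyl methine, and the C5 bridgehead must still be geranylated, which adds several hindered steps. Enantioselectivity for diazo ketones with such copper catalysts is variable, and insertion into the doubly allylic C–H bonds or cyclopropanation of the geranyl alkene competes.
- Comparison: the chosen route also draws its chirality from a catalytic reaction, and its electrophile delivers C8Me2 and a C7 handle in the ring-closing step.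

**Alternative 2:** The disconnection is C1–C2 (Dieckmann) together with one C8–CH3 bond. Me2CuLi adds to the tetrasubstituted enone A3. The resulting C1 enolate attacks the ester carbon of the E β-methoxyacrylate on C5 and closes ring A, giving A4, which is identical with 15.
- For: the gem-dimethyl carbon and the C1 quaternary bridgehead form in one operation, and the product already carries both geranyl groups and the prenyl group. No radical step, allylic oxidation or bridgehead alkylation is needed. After the key step this plan is clearly shorter than the chosen one.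
- Against: the effort moves into A3. Its C5 quaternary centre and its C7 centre must be set independently, with no symmetry to use. Cuprate addition to an α,β,β-trisubstituted enone with a branched γ-carbon is among the least favourable conjugate additions, and the silyl or boron activators that usually rescue it would trap the enolate. The fully substituted enolate must then attack an ester deactivated by its β-methoxy group, and the cuprate can instead add to the methoxyacrylate.
- Comparison: the chosen route offers a three-step symmetric precursor and one stereocentre that controls both bridgeheads, at the price of more steps afterwards.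

**Alternative 3:** The disconnection is C5–C6, made by a 1,2-shift. PhI(OAc)2 with KOH in methanol puts trivalent iodine on C5 of the hydrindanone A5 through the C4 enolate. The ring-fusion alkoxide on C9 then pushes C6 from C9 to C5 with loss of iodobenzene, giving the bicyclo[3.3.1]nonane A6 with a C5–H bridgehead and a C2 methyl enol ether.
- For: fused hydrindanes can be built with predictable facial control, the aryliodonio leaving group strongly drives migration, and the C9 ketone appears directly. On stereocontrol before ring formation this plan may be as good as the chosen one.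
- Against: under these conditions ketone enolates normally undergo α-hydroxylation through methoxide attack on the carbonyl. The C9 alcohol is β to the C4 ketone, so retro-aldol ring opening competes. Migration of C1 instead of C6 would contract the ring, and the anti alignment of the migrating bond depends on the ring fusion. A5 contains two adjacent fully substituted carbons (C1 and C9) and would need many steps, and after the key step the C5 geranylation, C3 aroylation and deprotection still remain.
- Comparison: the chosen ring closure has a close known reaction type behind it and a far shorter precursor.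

Key step: step 5

Remark on the chemistry (assumption 1): diene 5, the Birch reduction product of 1,3-dimethoxybenzene, is taken as a purchased starting material.
Remark on the chemistry (assumption 2): the C9 oxocarbenium ion formed in the ring closure is assumed to be trapped by the C7 silyloxy group as a bridged methyl ketal and not to lose its methyl group directly. The hydroxy ketone is therefore released in the same flask with a boron bromide.

## Route

Step 1
Reactants: 1 prenol (3-methylbut-2-en-1-ol)
Product: 3 [(2R)-3,3-dimethyloxiran-2-yl]methyl 4-methylbenzenesulfonate, via epoxy alcohol 2 (not isolated)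
Conditions: Ti(OiPr)4 (5 mol %), D-(−)-diisopropyl tartrate (7 mol %), t-BuOOH, 4 Å MS, CH2Cl2, −20 °C; P(OMe)3; then TsCl, Et3N, DMAP (cat.), −10 °C
Reagents that add atoms: tert-butyl hydroperoxide CC(C)(C)OO; 4-toluenesulfonyl chloride Cc1ccc(cc1)S(Cl)(=O)=O
Why: Katsuki–Sharpless asymmetric epoxidation; the D-(−)-tartrate ligand gives the (2R)-epoxy alcohol, the mirror image of the (2S) series known for the L-(+)-tartrate with geraniol. Sulfonylation in the same flask avoids isolating the volatile, water-soluble epoxy alcohol.

Step 2
Reactants: 3 [(2R)-3,3-dimethyloxiran-2-yl]methyl 4-methylbenzenesulfonate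
Product: 4 (2S)-2-(iodomethyl)-3,3-dimethyloxirane
Conditions: NaI, NaHCO3, acetone, rt, dark
Reagents that add atoms: sodium iodide [Na+].[I-]
Why: Finkelstein displacement at the primary carbon; the stereocentre is untouched, and the descriptor changes from R to S only because CH2I outranks the ring carbon.

Step 3
Reactants: 5 1,5-dimethoxycyclohexa-1,4-diene; 6 geranyl bromide
Product: 7 6-[(2E)-3,7-dimethylocta-2,6-dien-1-yl]-1,5-dimethoxycyclohexa-1,4-diene
Conditions: t-BuLi, THF, −78 °C; then 6, −78 °C to rt
Reagents that add atoms: none
Why: Deprotonation occurs at the doubly allylic carbon between the two methoxy-bearing carbons, which keeps the charge of the pentadienyl anion off the oxygenated carbons. The anion is alkylated at its central carbon by direct displacement on the primary allylic bromide, so the E alkene is kept.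

Step 4
Reactants: 7 6-geranyl-1,5-dimethoxycyclohexa-1,4-diene; 4 (2S)-2-(iodomethyl)-3,3-dimethyloxirane
Product: 8 6-geranyl-6-{[(2R)-3,3-dimethyloxiran-2-yl]methyl}-1,5-dimethoxycyclohexa-1,4-diene
Conditions: t-BuLi, THF, −78 to −40 °C; then 4, −78 to 0 °C
Reagents that add atoms: none
Why: A second deprotonation at the same carbon and alkylation at the central carbon of the anion gives the quaternary centre; a primary iodide next to an epoxide is an activated electrophile for this direct displacement. The new quaternary carbon carries two identical ring arms, so the epoxide carbon remains the only stereocentre.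

Step 5
Reactants: 8 6-geranyl-6-{[(2R)-3,3-dimethyloxiran-2-yl]methyl}-1,5-dimethoxycyclohexa-1,4-diene
Product: 10 (1S,5S,7R)-5-geranyl-7-hydroxy-4-methoxy-8,8-dimethylbicyclo[3.3.1]non-3-en-9-one, via bridged methyl ketal 9 (not isolated)
Conditions: Me3SiOTf (0.3 equiv), 2,6-di-tert-butyl-4-methylpyridine, CH2Cl2, −78 °C; then Me2BBr, −78 °C; aq. NaHCO3
Reagents that add atoms: water O
Why: Silylation of the epoxide oxygen by Me3SiOTf weakens the tertiary C8–O bond, and the electron-rich β-carbon C1 of one methyl enol ether displaces it from the rear, forming C1–C8 and leaving a methoxy oxocarbenium ion at C9; the closest known reaction type is the Lewis-acid epoxide-opening cyclisation of 6,6-dialkyl-1,5-dimethoxycyclohexa-1,4-dienes, an epoxide-initiated cation–olefin cyclisation with an enol ether as terminator. Ring B (C1–C8–C7–C6–C5–C9) closes in a 6-endo mode at the epoxide with the enol ether double bond inside the new ring (6-enolendo); the 5-exo alternative at C7 is disfavoured because the developing positive charge sits on the gem-dimethyl carbon. Rear-side attack demands an anti arrangement O–C7–C8–C1, which in a chair-like transition state places the C7 oxygen equatorial, and with the (R)-epoxide only one of the two diastereotopic enol ethers can reach C8 in that chair while the other needs a boat, so the C7 centre selects the nucleophile and thereby fixes C1 and C5 together (both S in 10). The oxocarbenium ion is expected to be captured by the C7 silyloxy oxygen once ring B flips to a boat (5-exo-trig, with return of the silyl cation to the cycle), giving bridged ketal 9, a closure open only to the chair-derived isomer. Me2BBr then ionises 9 on the side of the bridging oxygen, because the other ionisation would give a bridgehead oxocarbenium ion of an oxanorbornane, and hydrolytic work-up releases the C9 ketone and the C7 alcohol. The step needs the epoxide to react with an enol ether and not with a geranyl alkene, which the far higher nucleophilicity of enol ethers secures, and it needs the enol ethers to survive, which the hindered pyridine base secures by removing adventitious acid.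

Step 6
Reactants: 10 (1S,5S,7R)-5-geranyl-7-hydroxy-4-methoxy-8,8-dimethylbicyclo[3.3.1]non-3-en-9-one
Product: 11 O-[(1S,5S,7R)-5-geranyl-4-methoxy-8,8-dimethyl-9-oxobicyclo[3.3.1]non-3-en-7-yl] S-methyl carbonodithioate
Conditions: NaH, CS2, THF, 0 °C to rt; then MeI
Reagents that add atoms: carbon disulfide S=C=S; iodomethane CI
Why: Xanthate formation from the alkoxide, carbon disulfide and methyl iodide; no enolisable position competes, since C5 is quaternary and C1–H is a bridgehead hydrogen next to one ketone only.

Step 7
Reactants: 11 the C7 xanthate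
Product: 12 (1S,5S,7R)-7-allyl-5-geranyl-4-methoxy-8,8-dimethylbicyclo[3.3.1]non-3-en-9-one
Conditions: Bu3SnCH2CH=CH2, AIBN, benzene, 80 °C
Reagents that add atoms: allyltributylstannane C=CC[Sn](CCCC)(CCCC)CCCC
Why: Keck radical allylation: stannyl radical addition to the thiocarbonyl, C7–O cleavage and allyl transfer from the stannane. The planar C7 radical should be attacked on the exo face, away from ring A, which puts the allyl group equatorial (7R, the target configuration). The original C7 oxygen centre is erased here after having done its work in step 5.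

Step 8
Reactants: 12 the C7-allyl compound
Product: 13 (1S,5S,7R)-5-geranyl-4-methoxy-8,8-dimethyl-7-(3-methylbut-2-en-1-yl)bicyclo[3.3.1]non-3-en-9-one
Conditions: (H2IMes)(PCy3)Cl2Ru=CHPh (second-generation Grubbs catalyst, 5 mol %), 2-methyl-2-butene/CH2Cl2, 40 °C
Reagents that add atoms: 2-methyl-2-butene CC=C(C)C
Why: Olefin cross-metathesis; the monosubstituted alkene reacts much faster than the trisubstituted geranyl alkenes, and exchange at the isopropylidene end of the geranyl group is degenerate.

Step 9
Reactants: 13 the C7-prenyl enol ether
Product: 14 (1R,5S,7R)-5-geranyl-4-methoxy-8,8-dimethyl-7-(3-methylbut-2-en-1-yl)bicyclo[3.3.1]non-3-ene-2,9-dione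
Conditions: t-BuOOH, PhI(OAc)2, K2CO3, EtOAc, −20 °C
Reagents that add atoms: tert-butyl hydroperoxide CC(C)(C)OO
Why: Radical allylic oxidation: tert-butylperoxyl radicals abstract hydrogen, the allyl radical is trapped as a peroxide, and base-induced Kornblum–DeLaMare collapse gives the ketone. The ring-held C2–H bonds next to the enol ether are the most activated C–H bonds, and the product is the vinylogous ester; no stereocentre is involved (the C1 descriptor changes by priority only).

Step 10
Reactants: 14 the vinylogous ester; 6 geranyl bromide
Product: 15 (1R,5S,7R)-1,5-digeranyl-4-methoxy-8,8-dimethyl-7-(3-methylbut-2-en-1-yl)bicyclo[3.3.1]non-3-ene-2,9-dione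
Conditions: LiN(i-Pr)2, THF, −78 °C; then 6, −78 to 0 °C
Reagents that add atoms: none
Why: Bridgehead deprotonation and alkylation; C1–H is acidified by the C2 and C9 carbonyls, and a bridgehead enolate is tolerated in this ring system. The bicycle allows only retention at C1, and a C3-lithiated vinylogous ester, if formed, does not alkylate with an allylic bromide without copper.

Step 11
Reactants: 16 3,4-dihydroxybenzoic acid
Product: 17 tert-butyldimethylsilyl 3,4-bis(tert-butyldimethylsilyloxy)benzoate
Conditions: t-BuMe2SiCl, imidazole, DMF, rt
Reagents that add atoms: tert-butyldimethylsilyl chloride CC(C)(C)[Si](C)(C)Cl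
Why: Exhaustive silylation of both phenols and the acid.

Step 12
Reactants: 17 the tris-silyl derivative
Product: 18 3,4-bis(tert-butyldimethylsilyloxy)benzoyl chloride
Conditions: (COCl)2, DMF (cat.), CH2Cl2, 0 °C to rt
Reagents that add atoms: oxalyl chloride O=C(Cl)C(Cl)=O
Why: Conversion of a silyl ester into the acid chloride by the chloroiminium species from oxalyl chloride and DMF; no hydrogen chloride is formed, so the aryl silyl ethers should survive.

Step 13
Reactants: 15 the 1,5-digeranyl vinylogous ester; 18 the aroyl chloride
Product: 19 (1S,5S,7R)-3-[3,4-bis(tert-butyldimethylsilyloxy)benzoyl]-1,5-digeranyl-4-methoxy-8,8-dimethyl-7-(3-methylbut-2-en-1-yl)bicyclo[3.3.1]non-3-ene-2,9-dione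
Conditions: lithium 2,2,6,6-tetramethylpiperidide, THF, −78 °C; then 18, −78 °C
Reagents that add atoms: none
Why: α-Lithiation of the vinylogous ester at the vinylic C3–H, which lies between the carbonyl and the methoxy-bearing carbon, followed by C-acylation; C1 is now quaternary, so no other acidic site competes.

Step 14
Reactants: 19 the C3-aroyl methyl enol ether
Product: 20 (1S,5S,7R)-3-[3,4-bis(tert-butyldimethylsilyloxy)benzoyl]-1,5-digeranyl-4-hydroxy-8,8-dimethyl-7-(3-methylbut-2-en-1-yl)bicyclo[3.3.1]non-3-ene-2,9-dione
Conditions: LiCl, DMSO (anhydrous), 120 °C; aq. HCl work-up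
Reagents that add atoms: none
Why: Chloride attacks the O-methyl group in a Krapcho-type direct displacement, with the β-triketone enolate as leaving group. No hydroxide is present, so the non-enolisable 1,3-diketones are not cleaved; the medium is anhydrous, so the aryl silyl ethers should largely survive, and any partial loss is completed in step 15.

Step 15
Reactants: 20 the bis-silyl enol
Product: 21 (1S,5S,7R)-3-(3,4-dihydroxybenzoyl)-1,5-bis[(2E)-3,7-dimethylocta-2,6-dien-1-yl]-4-hydroxy-8,8-dimethyl-7-(3-methylbut-2-en-1-yl)bicyclo[3.3.1]non-3-ene-2,9-dione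
Conditions: Bu4NF, AcOH, THF, 0 °C
Reagents that add atoms: none
Why: Fluoride cleavage of the two aryl silyl ethers, buffered with acetic acid so that the catechol and the enol are not held under basic conditions.

## Compound list

1 | prenol (3-methylbut-2-en-1-ol) | CC(C)=CCO | starting material
2 | [(2R)-3,3-dimethyloxiran-2-yl]methanol | OC[C@H]1OC1(C)C | intermediate
3 | [(2R)-3,3-dimethyloxiran-2-yl]methyl 4-methylbenzenesulfonate | Cc1ccc(cc1)S(=O)(=O)OC[C@H]1OC1(C)C | intermediate
4 | (2S)-2-(iodomethyl)-3,3-dimethyloxirane | IC[C@H]1OC1(C)C | intermediate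
5 | 1,5-dimethoxycyclohexa-1,4-diene | COC1=CCC=C(OC)C1 | starting material
6 | geranyl bromide, (2E)-1-bromo-3,7-dimethylocta-2,6-diene | CC(C)=CCC/C(C)=C/CBr | starting material
7 | 6-[(2E)-3,7-dimethylocta-2,6-dien-1-yl]-1,5-dimethoxycyclohexa-1,4-diene | CC(C)=CCC/C(C)=C/CC1C(OC)=CCC=C1OC | intermediate
8 | 6-geranyl-6-{[(2R)-3,3-dimethyloxiran-2-yl]methyl}-1,5-dimethoxycyclohexa-1,4-diene | CC(C)=CCC/C(C)=C/CC1(C[C@H]2OC2(C)C)C(OC)=CCC=C1OC | intermediate
9 | (1S,5S,7R,9R)-5-geranyl-4,9-dimethoxy-8,8-dimethyl-7,9-epoxybicyclo[3.3.1]non-3-ene (bridged methyl ketal, oxygen bridge C7–O–C9) | CC(C)=CCC/C(C)=C/C[C@]12C[C@@H]3C(C)(C)[C@H](CC=C1OC)[C@@]2(OC)O3 | intermediate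
10 | (1S,5S,7R)-5-geranyl-7-hydroxy-4-methoxy-8,8-dimethylbicyclo[3.3.1]non-3-en-9-one | CC(C)=CCC/C(C)=C/C[C@]12C[C@@H](O)C(C)(C)[C@H](CC=C1OC)C2=O | intermediate
11 | O-[(1S,5S,7R)-5-geranyl-4-methoxy-8,8-dimethyl-9-oxobicyclo[3.3.1]non-3-en-7-yl] S-methyl carbonodithioate | CC(C)=CCC/C(C)=C/C[C@]12C[C@@H](OC(=S)SC)C(C)(C)[C@H](CC=C1OC)C2=O | intermediate
12 | (1S,5S,7R)-7-allyl-5-geranyl-4-methoxy-8,8-dimethylbicyclo[3.3.1]non-3-en-9-one | CC(C)=CCC/C(C)=C/C[C@]12C[C@@H](CC=C)C(C)(C)[C@H](CC=C1OC)C2=O | intermediate
13 | (1S,5S,7R)-5-geranyl-4-methoxy-8,8-dimethyl-7-(3-methylbut-2-en-1-yl)bicyclo[3.3.1]non-3-en-9-one | CC(C)=CCC/C(C)=C/C[C@]12C[C@@H](CC=C(C)C)C(C)(C)[C@H](CC=C1OC)C2=O | intermediate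
14 | (1R,5S,7R)-5-geranyl-4-methoxy-8,8-dimethyl-7-(3-methylbut-2-en-1-yl)bicyclo[3.3.1]non-3-ene-2,9-dione | CC(C)=CCC/C(C)=C/C[C@]12C[C@@H](CC=C(C)C)C(C)(C)[C@H](C(=O)C=C1OC)C2=O | intermediate
15 | (1R,5S,7R)-1,5-digeranyl-4-methoxy-8,8-dimethyl-7-(3-methylbut-2-en-1-yl)bicyclo[3.3.1]non-3-ene-2,9-dione | CC(C)=CCC/C(C)=C/C[C@]12C[C@@H](CC=C(C)C)C(C)(C)[C@](C/C=C(\C)CCC=C(C)C)(C(=O)C=C1OC)C2=O | intermediate
16 | 3,4-dihydroxybenzoic acid | O=C(O)c1ccc(O)c(O)c1 | starting material
17 | tert-butyldimethylsilyl 3,4-bis(tert-butyldimethylsilyloxy)benzoate | O=C(O[Si](C)(C)C(C)(C)C)c1ccc(O[Si](C)(C)C(C)(C)C)c(O[Si](C)(C)C(C)(C)C)c1 | intermediate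
18 | 3,4-bis(tert-butyldimethylsilyloxy)benzoyl chloride | O=C(Cl)c1ccc(O[Si](C)(C)C(C)(C)C)c(O[Si](C)(C)C(C)(C)C)c1 | intermediate
19 | (1S,5S,7R)-3-[3,4-bis(tert-butyldimethylsilyloxy)benzoyl]-1,5-digeranyl-4-methoxy-8,8-dimethyl-7-(3-methylbut-2-en-1-yl)bicyclo[3.3.1]non-3-ene-2,9-dione | CC(C)=CCC/C(C)=C/C[C@]12C[C@@H](CC=C(C)C)C(C)(C)[C@](C/C=C(\C)CCC=C(C)C)(C(=O)C(C(=O)c3ccc(O[Si](C)(C)C(C)(C)C)c(O[Si](C)(C)C(C)(C)C)c3)=C1OC)C2=O | intermediate
20 | (1S,5S,7R)-3-[3,4-bis(tert-butyldimethylsilyloxy)benzoyl]-1,5-digeranyl-4-hydroxy-8,8-dimethyl-7-(3-methylbut-2-en-1-yl)bicyclo[3.3.1]non-3-ene-2,9-dione | CC(C)=CCC/C(C)=C/C[C@]12C[C@@H](CC=C(C)C)C(C)(C)[C@](C/C=C(\C)CCC=C(C)C)(C(=O)C(C(=O)c3ccc(O[Si](C)(C)C(C)(C)C)c(O[Si](C)(C)C(C)(C)C)c3)=C1O)C2=O | intermediate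
21 | (1S,5S,7R)-3-(3,4-dihydroxybenzoyl)-1,5-bis[(2E)-3,7-dimethylocta-2,6-dien-1-yl]-4-hydroxy-8,8-dimethyl-7-(3-methylbut-2-en-1-yl)bicyclo[3.3.1]non-3-ene-2,9-dione | CC(C)=CCC/C(C)=C/C[C@]12C[C@@H](CC=C(C)C)C(C)(C)[C@](C/C=C(\C)CCC=C(C)C)(C(=O)C(C(=O)c3ccc(O)c(O)c3)=C1O)C2=O | target

## Step count and least certain steps

Total: 15 steps. Longest linear sequence: 12 steps (1, 2, 4, 5, 6, 7, 8, 9, 10, 13, 14, 15, from prenol). The enantiomeric purity of 21 should equal that of 3 multiplied by the group selectivity of step 5, because step 7 re-sets C7; a minor isomer from step 5 therefore has to be removed at 10 or 11, before step 7.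

**Step 5 (key step).**
- What may go wrong: incomplete discrimination between the two enol ethers if a boat pathway competes, which would appear later as loss of enantiomeric purity. A hydride shift or proton loss at the C8 cation may precede ring closure. In the second half of the operation, the boron bromide may protonate and cleave the C3=C4 enol ether.
- Fallback: set out from 8, run only the silyl triflate stage and isolate 9. The oxygen bridge can form only from the chair-derived isomer, so isolating the ketal removes the other one. Oxidise C2 at this stage with the hydroperoxide and iodane system of step 9 to the ketal vinylogous ester F1; neither a free alcohol nor the C9 ketone is exposed, and the prenyl group is not yet present. Open the ketal of the now robust vinylogous ester with Me2BBr to the hydroxy enone F2, convert it into the xanthate F3, and carry out the radical allylation to the allyl enone F4. Cross-metathesis as in step 8 then rejoins the route at 14.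

**Step 9.**
- What may go wrong: hydrogen abstraction at the other allylic positions of the geranyl and prenyl groups, or trapping of the allyl radical at C4 with loss of the enol ether, because the radical chain discriminates only by bond strength.
- Fallback: set out from 13 and use a polar sequence. Hydrolyse the enol ether with aqueous oxalic acid to the 4,9-dione F5. Dehydrogenate it by Saegusa–Ito oxidation (LiN(i-Pr)2 and Me3SiCl, then Pd(OAc)2) to the enone F6; only C3 can be enolised, because C5 is quaternary. Oxidise the enone at its β-carbon under Wacker-type conditions (Na2PdCl4, t-BuOOH, aqueous acetic acid) to the 2,4,9-trione F7. O-Methylation with Me3SiCHN2 in methanol rejoins the route at 14; the 2-methoxy regioisomer formed alongside would be separated and returned to F7 by hydrolysis.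

**Step 10.**
- What may go wrong: competing lithiation at the vinylic C3–H, or proton return in place of alkylation at a bridgehead crowded by the C8 methyl groups.
- Fallback: set out from 14 and block C3 first. Lithium 2,2,6,6-tetramethylpiperidide in the presence of Me3SiCl gives the C3 vinylsilane F8. Bridgehead deprotonation and alkylation with 6 then give the silylated digeranyl compound F9, and Bu4NF removes the silyl group to rejoin the route at 15.

**Step 8.**
- What may go wrong: metathesis at the geranyl alkenes, which would truncate a geranyl group, or early catalyst death on a crowded substrate.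
- Fallback: set out from 11 and avoid metathesis. Radical addition of the C7 radical (Bu3SnH, AIBN, slow addition) to vinylboronic acid pinacol ester gives the boronate F10, again by exo attack. Oxidation with NaBO3 gives the primary alcohol F11, and Dess–Martin oxidation gives the aldehyde F12. A Wittig reaction with Ph3P=CMe2 then rejoins the route at 13, bypassing steps 7 and 8.

## Further compounds

F1 | step 5 | C2 ketone of ketal 9: 5-geranyl-4,9-dimethoxy-8,8-dimethyl-7,9-epoxybicyclo[3.3.1]non-3-en-2-one | CC(C)=CCC/C(C)=C/C[C@]12C[C@@H]3C(C)(C)[C@H](C(=O)C=C1OC)[C@@]2(OC)O3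
F2 | step 5 | 5-geranyl-7-hydroxy-4-methoxy-8,8-dimethylbicyclo[3.3.1]non-3-ene-2,9-dione | CC(C)=CCC/C(C)=C/C[C@]12C[C@@H](O)C(C)(C)[C@H](C(=O)C=C1OC)C2=O
F3 | step 5 | O-(5-geranyl-4-methoxy-8,8-dimethyl-2,9-dioxobicyclo[3.3.1]non-3-en-7-yl) S-methyl carbonodithioate | CC(C)=CCC/C(C)=C/C[C@]12C[C@@H](OC(=S)SC)C(C)(C)[C@H](C(=O)C=C1OC)C2=O
F4 | step 5 | 7-allyl-5-geranyl-4-methoxy-8,8-dimethylbicyclo[3.3.1]non-3-ene-2,9-dione | CC(C)=CCC/C(C)=C/C[C@]12C[C@@H](CC=C)C(C)(C)[C@H](C(=O)C=C1OC)C2=O
F5 | step 9 | 5-geranyl-8,8-dimethyl-7-prenylbicyclo[3.3.1]nonane-4,9-dione (route numbering) | CC(C)=CCC/C(C)=C/C[C@]12C[C@@H](CC=C(C)C)C(C)(C)[C@H](CCC1=O)C2=O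
F6 | step 9 | 5-geranyl-8,8-dimethyl-7-prenylbicyclo[3.3.1]non-2-ene-4,9-dione (route numbering) | CC(C)=CCC/C(C)=C/C[C@]12C[C@@H](CC=C(C)C)C(C)(C)[C@H](C=CC1=O)C2=O
F7 | step 9 | 5-geranyl-8,8-dimethyl-7-prenylbicyclo[3.3.1]nonane-2,4,9-trione | CC(C)=CCC/C(C)=C/C[C@]12C[C@@H](CC=C(C)C)C(C)(C)[C@H](C(=O)CC1=O)C2=O
F8 | step 10 | 3-(trimethylsilyl) derivative of 14 | CC(C)=CCC/C(C)=C/C[C@]12C[C@@H](CC=C(C)C)C(C)(C)[C@H](C(=O)C([Si](C)(C)C)=C1OC)C2=O
F9 | step 10 | 3-(trimethylsilyl) derivative of 15 | CC(C)=CCC/C(C)=C/C[C@]12C[C@@H](CC=C(C)C)C(C)(C)[C@](C/C=C(\C)CCC=C(C)C)(C(=O)C([Si](C)(C)C)=C1OC)C2=O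
F10 | step 8 | 5-geranyl-4-methoxy-8,8-dimethyl-7-[2-(4,4,5,5-tetramethyl-1,3,2-dioxaborolan-2-yl)ethyl]bicyclo[3.3.1]non-3-en-9-one | CC(C)=CCC/C(C)=C/C[C@]12C[C@@H](CCB3OC(C)(C)C(C)(C)O3)C(C)(C)[C@H](CC=C1OC)C2=O
F11 | step 8 | 5-geranyl-7-(2-hydroxyethyl)-4-methoxy-8,8-dimethylbicyclo[3.3.1]non-3-en-9-one | CC(C)=CCC/C(C)=C/C[C@]12C[C@@H](CCO)C(C)(C)[C@H](CC=C1OC)C2=O
F12 | step 8 | (5-geranyl-4-methoxy-8,8-dimethyl-9-oxobicyclo[3.3.1]non-3-en-7-yl)acetaldehyde | CC(C)=CCC/C(C)=C/C[C@]12C[C@@H](CC=O)C(C)(C)[C@H](CC=C1OC)C2=O
A1 | alternative 1 | 6-(3-diazo-2-oxopropyl)-6-geranyl-1,5-dimethoxycyclohexa-1,4-diene | CC(C)=CCC/C(C)=C/CC1(CC(=O)C=[N+]=[N-])C(OC)=CCC=C1OC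
A2 | alternative 1 | methoxycyclopropyl ketone tricycle (cyclopentanone fused to the methoxycyclopropane, remaining methyl enol ether intact) | CC(C)=CCC/C(C)=C/C[C@@]12CC(=O)[C@H]3[C@@H](CC=C1OC)[C@@]23OC
A3 | alternative 2 | 2,6-digeranyl-3-methyl-4-prenylcyclohex-2-enone carrying a methyl (E)-3-methoxyacrylate unit on the geranyl-bearing C6 of the ring | CC(C)=CCC/C(C)=C/C[C@@]1(/C(OC)=C\C(=O)OC)C[C@@H](CC=C(C)C)C(C)=C(C/C=C(\C)CCC=C(C)C)C1=O
A4 | alternative 2 | 1,5-digeranyl-4-methoxy-8,8-dimethyl-7-prenylbicyclo[3.3.1]non-3-ene-2,9-dione (identical with 15) | CC(C)=CCC/C(C)=C/C[C@]12C[C@@H](CC=C(C)C)C(C)(C)[C@](C/C=C(\C)CCC=C(C)C)(C(=O)C=C1OC)C2=O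
A5 | alternative 3 | cis-fused hydrindenone with ring-fusion hydroxyl on C9, geranyl on C1, C2 methyl enol ether and C4 ketone | O[C@]12CC(=O)C=C(OC)[C@@]1(C/C=C(\C)CCC=C(C)C)C(C)(C)[C@H](CC=C(C)C)C2
A6 | alternative 3 | 1-geranyl-2-methoxy-8,8-dimethyl-7-prenylbicyclo[3.3.1]non-2-ene-4,9-dione with C5–H | [C@H]12C[C@@H](CC=C(C)C)C(C)(C)[C@](C/C=C(\C)CCC=C(C)C)(C(OC)=CC1=O)C2=O
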